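**Assumptions (one line each)**
- Ortho C-prenylation of 4-hydroxybenzaldehyde in aqueous NaOH (Step 1) is taken to be the major pathway, with O-prenylation as a minor, separable by-product.
- The target is (2R), confirmed from the SMILES by CIP analysis (O > aryl > CH2 > H).
- The pseudo-enantiomer of catalyst 11 that gives the (2R)-flavanone is used in Step 6. The configuration of 12 must be confirmed by chiral HPLC.
- The 7-OH is kept as a MOM ether until the last step. A free 7-phenoxide can push open the pyranone ring (retro-oxa-Michael) and racemize C2.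

## Retrosynthesis

- The target is obtained from the (2R)-7-O-MOM flavanone by MOM removal. The flavanone comes from an enantioselective intramolecular oxa-Michael addition of the 2'-OH onto a 2'-hydroxychalcone. This step sets the only stereocenter.
- The chalcone comes from Claisen–Schmidt condensation of 4'-O-MOM-2'-hydroxyacetophenone with an 8-prenyl-2,2-dimethylchromene-6-carbaldehyde.
- The chromene ring of the aldehyde is built by propargyl Claisen rearrangement and 6π-oxa-electrocyclization of a 3-prenyl-4-(1,1-dimethylpropargyloxy)benzaldehyde. That ether comes from 4-hydroxybenzaldehyde by ortho-prenylation and O-propargylation.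
- Ring order: chromene ring first, then the chalcone C–C bond, then the pyranone ring (stereocenter) last.

## Route

**Step 1**
- Reactants: 1 (4-hydroxybenzaldehyde), 2 (prenyl bromide)
- Product: 3 (4-hydroxy-3-(3-methylbut-2-en-1-yl)benzaldehyde)
- Conditions: NaOH (1 equiv), H2O, 0 °C → rt, 24 h
- Reagents that add atoms: prenyl bromide, CC(C)=CCBr
- Why: In water the phenoxide oxygen is strongly hydrogen-bonded, so the free ortho carbon attacks the allylic bromide (SN2 C-alkylation). O-prenyl and 3,5-diprenyl by-products are removed by chromatography.

**Step 2**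
- Reactants: 3, 4 (3-chloro-3-methylbut-1-yne)
- Product: 5 (3-prenyl-4-[(2-methylbut-3-yn-2-yl)oxy]benzaldehyde)
- Conditions: K2CO3, KI, CuI (cat.), DMF, 60 °C
- Reagents that add atoms: 3-chloro-3-methylbut-1-yne, CC(C)(Cl)C#C
- Why: Cu-assisted O-alkylation of the phenol with the tertiary propargylic chloride (Godfrey-type propargylation) gives the aryl 1,1-dimethylpropargyl ether.

**Step 3**
- Reactant: 5
- Product: 6 (2,2-dimethyl-8-(3-methylbut-2-en-1-yl)-2H-chromene-6-carbaldehyde)
- Conditions: N,N-diethylaniline, 190 °C, 3 h
- Reagents that add atoms: none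
- Why: Aromatic propargyl Claisen [3,3] rearrangement gives an allenyl dienone. Tautomerization to the o-allenylphenol and a 1,5-H shift give the o-quinone methide diene, and 6π-oxa-electrocyclization closes the 2H-chromene. The only free ortho position (C5) closes the ring because the other ortho position carries the prenyl group.

**Step 4**
- Reactants: 7 (2',4'-dihydroxyacetophenone), 8 (chloromethyl methyl ether)
- Product: 9 (1-[2-hydroxy-4-(methoxymethoxy)phenyl]ethan-1-one)
- Conditions: MOMCl, iPr2NEt, CH2Cl2, 0 °C → rt
- Reagents that add atoms: chloromethyl methyl ether, COCCl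
- Why: The 2'-OH is hydrogen-bonded to the carbonyl and much less nucleophilic, so only the 4'-OH is protected as the MOM acetal (chemoselective O-alkylation).

**Step 5**
- Reactants: 6, 9
- Product: 10 ((E)-3-(2,2-dimethyl-8-prenyl-2H-chromen-6-yl)-1-[2-hydroxy-4-(methoxymethoxy)phenyl]prop-2-en-1-one)
- Conditions: 50% aq. KOH, EtOH, 0 °C → rt, 48 h; then cold dilute HCl to pH ~5
- Reagents that add atoms: none
- Why: Claisen–Schmidt (aldol/E1cB) condensation. The MOM acetal, prenyl alkene and chromene alkene are base-stable. The chalcone stays as its open phenoxide in strong base, and the cold mild acid quench avoids uncontrolled racemic cyclization. The E-chalcone is formed.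

**Step 6**
- Reactants: 10, 11 (quinine- or quinidine-derived 9-epi-amino thiourea catalyst)
- Product: 12 ((2R)-7-(methoxymethoxy)-2-(2,2-dimethyl-8-prenyl-2H-chromen-6-yl)chroman-4-one)
- Conditions: 11 (20 mol %, pseudo-enantiomer giving the (2R)-flavanone), toluene, rt, 4 d
- Reagents that add atoms: none (11 is a catalyst and is not incorporated)
- Why: Intramolecular oxa-Michael addition (bifunctional organocatalysis). The tertiary amine of 11 deprotonates the 2'-OH, and the thiourea N–H groups bind and activate the enone carbonyl. Face-selective C–O bond formation closes the pyranone ring and sets C2 as R. Because the 7-O is acylated-free but alkyl-protected as the MOM ether, the product is less prone to retro-Michael racemization, and ee can be upgraded by recrystallization.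

**Step 7**
- Reactant: 12
- Product: 13 (ent-abyssinone III)
- Conditions: TsOH·H2O (0.3 equiv), MeOH/CH2Cl2 (1:1), 35 °C, monitor by TLC
- Reagents that add atoms: none
- Why: Acid-catalysed acetal exchange with methanol removes the MOM group (lost as CH2(OMe)2). These mild conditions leave the C2 stereocenter, the prenyl alkene and the chromene intact, and the ketone and ring oxygen are untouched.

## Compound list

1 | 4-hydroxybenzaldehyde | O=Cc1ccc(O)cc1 | starting material
2 | prenyl bromide (1-bromo-3-methylbut-2-ene) | CC(C)=CCBr | starting material (reagent)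
3 | 4-hydroxy-3-prenylbenzaldehyde | CC(C)=CCc1cc(C=O)ccc1O | intermediate
4 | 3-chloro-3-methylbut-1-yne | CC(C)(Cl)C#C | starting material (reagent)
5 | 3-prenyl-4-[(2-methylbut-3-yn-2-yl)oxy]benzaldehyde | CC(C)=CCc1cc(C=O)ccc1OC(C)(C)C#C | intermediate
6 | 2,2-dimethyl-8-prenyl-2H-chromene-6-carbaldehyde | CC(C)=CCc1cc(C=O)cc2C=CC(C)(C)Oc12 | intermediate
7 | 2',4'-dihydroxyacetophenone | CC(=O)c1ccc(O)cc1O | starting material
8 | chloromethyl methyl ether (MOMCl) | COCCl | starting material (reagent)
9 | 2'-hydroxy-4'-(methoxymethoxy)acetophenone | CC(=O)c1ccc(OCOC)cc1O | intermediate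
10 | (E)-chalcone from 6 and 9 | CC(C)=CCc1cc(/C=C/C(=O)c2ccc(OCOC)cc2O)cc2C=CC(C)(C)Oc12 | intermediate
11 | N-[3,5-bis(trifluoromethyl)phenyl]-N'-(9-deoxy-9-epi-quinin-9-yl or -quinidin-9-yl)thiourea (9-epi-amino-cinchona thiourea, drawn without its configuration) | COC1=CC2=C(C=CN=C2C=C1)C(C3CC4CCN3CC4C=C)NC(=S)Nc5cc(cc(c5)C(F)(F)F)C(F)(F)F | starting material (organocatalyst, not incorporated)
12 | (2R)-7-(methoxymethoxy)-2-(2,2-dimethyl-8-prenylchromen-6-yl)chroman-4-one | CC(C)=CCc1cc([C@H]2CC(=O)c3ccc(OCOC)cc3O2)cc2C=CC(C)(C)Oc12 | intermediate
13 | ent-abyssinone III, (2R) | CC(C)=CCc1cc([C@H]2CC(=O)c3ccc(O)cc3O2)cc2c1OC(C)(C)C=C2 | target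

## Totals

- Total steps: 7.
- Longest linear sequence: 6 steps (1 → 3 → 5 → 6 → 10 → 12 → 13, i.e. Steps 1, 2, 3, 5, 6, 7). Step 4 is a separate branch that makes 9.

## Three steps most likely to fail

1. **Step 6 (enantioselective oxa-Michael).** Risks are low conversion, reversibility and moderate ee for a relatively electron-rich, unactivated chalcone.
   - Fallback: cyclize 10 racemically (NaOAc, EtOH, reflux) and resolve 12 by preparative chiral-phase HPLC.
2. **Step 1 (ortho C-prenylation).** Risks are poor C/O selectivity, over-alkylation and low yield.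
   - Fallback: allylate 1 to the aryl ether, do a thermal Claisen rearrangement to 3-allyl-4-hydroxybenzaldehyde, then cross-metathesis with 2-methyl-2-butene (Grubbs II) to give 3.
3. **Step 7 (MOM removal).** The acid-sensitive chromene and prenyl alkene could be damaged, or C2 could erode.
   - Fallback: carry a 4'-O-allyl group instead of MOM (allyl bromide in Step 4), then remove it under neutral conditions in the last step (Pd(PPh3)4, morpholine).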